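Everything rests on cutting the bond between the tertiary stereocentre C2 (the CH that carries the acyloxymethyl arm and the benzylic carbinol C3) and the allylic CH2 of the 3,4-dimethoxystyryl chain. The key step exploits the 1,3-relationship between the C3 hydroxyl next to the 4-methoxyphenyl ring and the acyloxymethyl carbon, taken as a masked ester: the chelated dilithium dianion of (S)-β-hydroxy ester 2 is C-alkylated by (E)-cinnamyl bromide 4 (Fráter–Seebach). One operation joins both aryl halves, keeps the E-alkene and sets C2 anti to C3. The precursor pair is an aldol-type ester and an allylic bromide; reduction, primary tosylation and SN2 esterification with caesium (Z)-sarracinate finish.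

Key step: step 3

Remark: compounds 1, 3 and 9 are taken as commercially available. The facial sense of the transfer hydrogenation in step 1 is assumed to follow that of aryl methyl ketones.

Step 1
Reactants: 1 ethyl 3-(4-methoxyphenyl)-3-oxopropanoate
Product: 2 ethyl (3S)-3-hydroxy-3-(4-methoxyphenyl)propanoate
Conditions: RuCl[(S,S)-TsDPEN](p-cymene) (1 mol %), HCO2H/Et3N (5:2), DMF, 30 °C
Reagents that add atoms: none
Why: Noyori–Ikariya asymmetric transfer hydrogenation of an aryl ketone; the (S,S)-catalyst should deliver hydride to the face that gives the (S)-benzylic alcohol, which sets C3.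

Step 2
Reactants: 3 (E)-3-(3,4-dimethoxyphenyl)prop-2-en-1-ol
Product: 4 4-[(E)-3-bromoprop-1-en-1-yl]-1,2-dimethoxybenzene
Conditions: PBr3 (0.4 equiv), Et2O, 0 °C; used at once without purification
Reagents that add atoms: phosphorus tribromide, BrP(Br)Br
Why: Bromination of a primary allylic alcohol through its bromophosphite; the conjugated E-cinnamyl bromide is the thermodynamic allylic isomer, so the alkene geometry should be kept.

Step 3
Reactants: 2 ethyl (3S)-3-hydroxy-3-(4-methoxyphenyl)propanoate; 4 4-[(E)-3-bromoprop-1-en-1-yl]-1,2-dimethoxybenzene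
Product: 6 ethyl (2R,3S)-2-[(E)-3-(3,4-dimethoxyphenyl)prop-2-en-1-yl]-3-hydroxy-3-(4-methoxyphenyl)propanoate, via dilithium dianion 5 (not isolated)
Conditions: LDA (2.2 equiv), THF, −78 → −30 °C; then 4 (1.3 equiv), DMPU, −78 → −20 °C; aq. NH4Cl
Reagents that add atoms: none
Why: Double deprotonation of 2 gives the six-membered lithium chelate 5 (alkoxide and enolate oxygen bridged by lithium, enolate O–Li cis to C3), whose C2 displaces bromide from the primary allylic carbon of 4 in an SN2 step; this is a Fráter–Seebach alkylation, the anti-selective alkylation of β-hydroxy ester dianions with allylic halides. No ring is closed; the chelate is only a temporary control element. The new stereocentre C2 is controlled by the existing carbinol centre C3: in the half-chair chelate the 4-methoxyphenyl group shields one enolate face, so the electrophile should enter anti to it and give the (2R,3S)-anti ester, which maps onto the (S,S) target once the ester is reduced. The step needs C- over O-alkylation (secured by the soft enolate carbon and tight O–Li bonds), attack at the primary terminus of the allyl unit (unhindered, and it keeps the styrene conjugated and E), and alkylation faster than retro-aldol cleavage (lithium counter-ion, temperature at or below −20 °C, DMPU to speed the SN2 step).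

Step 4
Reactants: 6 ethyl (2R,3S)-2-[(E)-3-(3,4-dimethoxyphenyl)prop-2-en-1-yl]-3-hydroxy-3-(4-methoxyphenyl)propanoate
Product: 7 (1S,2S)-2-[(E)-3-(3,4-dimethoxyphenyl)prop-2-en-1-yl]-1-(4-methoxyphenyl)propane-1,3-diol
Conditions: LiAlH4, THF, 0 °C; then H2O/aq. NaOH
Reagents that add atoms: none
Why: Hydride reduction of the ester to the primary alcohol; the isolated styrene and both stereocentres are untouched, and C2 is no longer epimerisable afterwards (its descriptor changes to S only through the priority change).

Step 5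
Reactants: 7 (1S,2S)-2-[(E)-3-(3,4-dimethoxyphenyl)prop-2-en-1-yl]-1-(4-methoxyphenyl)propane-1,3-diol
Product: 8 (2S,3S)-2-[(E)-3-(3,4-dimethoxyphenyl)prop-2-en-1-yl]-3-hydroxy-3-(4-methoxyphenyl)propyl 4-methylbenzenesulfonate
Conditions: TsCl (1.05 equiv), Et3N, DMAP (cat.), CH2Cl2, −10 → 0 °C
Reagents that add atoms: p-toluenesulfonyl chloride, Cc1ccc(cc1)S(=O)(=O)Cl
Why: Selective sulfonylation of the primary hydroxyl of a 1,3-diol; the hindered secondary benzylic hydroxyl should react much more slowly at low temperature with one equivalent of reagent.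

Step 6
Reactants: 9 but-2-yn-1-ol
Product: 10 (Z)-2-(tributylstannyl)but-2-en-1-ol
Conditions: Bu3SnH (1.1 equiv), [Cp*RuCl]4 (1.5 mol %), CH2Cl2, rt
Reagents that add atoms: tributyltin hydride, CCCC[SnH](CCCC)CCCC
Why: Ruthenium-catalysed hydroxyl-directed trans-hydrostannation of a propargylic alcohol; hydrogen bonding of the OH to the Ru–Cl unit should place tin on the proximal carbon, and trans addition puts tin cis to the methyl group.

Step 7
Reactants: 10 (Z)-2-(tributylstannyl)but-2-en-1-ol
Product: 11 methyl (Z)-2-(hydroxymethyl)but-2-enoate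
Conditions: Pd(OAc)2 (5 mol %), Ph3As (10 mol %), 1,4-benzoquinone (1.5 equiv), TFA (cat.), CO (1 atm), MeOH, rt
Reagents that add atoms: carbon monoxide, [C-]#[O+]; methanol, CO
Why: Hydroxyl-assisted oxidative methoxycarbonylation of an alkenylstannane (Sn-to-Pd transmetalation, CO insertion, methanolysis, Pd(0) reoxidised by benzoquinone); the C–Sn bond is replaced with retention, so the methyl group ends up cis to the ester.

Step 8
Reactants: 11 methyl (Z)-2-(hydroxymethyl)but-2-enoate
Product: 12 caesium (Z)-2-(hydroxymethyl)but-2-enoate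
Conditions: CsOH·H2O (0.98 equiv), MeOH/H2O, 0 °C → rt; evaporate, dry azeotropically with toluene
Reagents that add atoms: caesium hydroxide, [Cs+].[OH-]
Why: Saponification with a slight deficit of hydroxide gives the dry caesium carboxylate directly, with no excess base carried forward; mild alkaline hydrolysis should leave the Z-enoate geometry intact.

Step 9
Reactants: 8 (2S,3S)-2-[(E)-3-(3,4-dimethoxyphenyl)prop-2-en-1-yl]-3-hydroxy-3-(4-methoxyphenyl)propyl 4-methylbenzenesulfonate; 12 caesium (Z)-2-(hydroxymethyl)but-2-enoate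
Product: 13 (2S,3S)-2-[(E)-3-(3,4-dimethoxyphenyl)prop-2-en-1-yl]-3-hydroxy-3-(4-methoxyphenyl)propyl (Z)-2-(hydroxymethyl)but-2-enoate
Conditions: 12 (1.5 equiv), DMF, 45–50 °C
Reagents that add atoms: none
Why: SN2 O-alkylation of a caesium carboxylate by a primary tosylate; the acyl group is never activated, so the Z-enoate cannot isomerise, and the carboxylate is far more nucleophilic than either free hydroxyl, so no protecting group is needed and no stereocentre is touched.

Compound list
1 | ethyl 3-(4-methoxyphenyl)-3-oxopropanoate | CCOC(=O)CC(=O)c1ccc(OC)cc1 | starting material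
2 | ethyl (3S)-3-hydroxy-3-(4-methoxyphenyl)propanoate | CCOC(=O)C[C@H](O)c1ccc(OC)cc1 | intermediate
3 | (E)-3-(3,4-dimethoxyphenyl)prop-2-en-1-ol | OC/C=C/c1ccc(OC)c(OC)c1 | starting material
4 | 4-[(E)-3-bromoprop-1-en-1-yl]-1,2-dimethoxybenzene | BrC/C=C/c1ccc(OC)c(OC)c1 | intermediate
5 | dilithium alkoxide-enolate of 2 (chelated dianion, enolate O–Li cis to C3) | CCO/C([O-])=C/[C@H]([O-])c1ccc(OC)cc1.[Li+].[Li+] | intermediate
6 | ethyl (2R,3S)-2-[(E)-3-(3,4-dimethoxyphenyl)prop-2-en-1-yl]-3-hydroxy-3-(4-methoxyphenyl)propanoate | CCOC(=O)[C@H](C/C=C/c1ccc(OC)c(OC)c1)[C@H](O)c1ccc(OC)cc1 | intermediate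
7 | (1S,2S)-2-[(E)-3-(3,4-dimethoxyphenyl)prop-2-en-1-yl]-1-(4-methoxyphenyl)propane-1,3-diol | OC[C@H](C/C=C/c1ccc(OC)c(OC)c1)[C@H](O)c1ccc(OC)cc1 | intermediate
8 | (2S,3S)-2-[(E)-3-(3,4-dimethoxyphenyl)prop-2-en-1-yl]-3-hydroxy-3-(4-methoxyphenyl)propyl 4-methylbenzenesulfonate | Cc1ccc(cc1)S(=O)(=O)OC[C@H](C/C=C/c1ccc(OC)c(OC)c1)[C@H](O)c1ccc(OC)cc1 | intermediate
9 | but-2-yn-1-ol | CC#CCO | starting material
10 | (Z)-2-(tributylstannyl)but-2-en-1-ol | C/C=C(/CO)[Sn](CCCC)(CCCC)CCCC | intermediate
11 | methyl (Z)-2-(hydroxymethyl)but-2-enoate | C/C=C(/CO)C(=O)OC | intermediate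
12 | caesium (Z)-2-(hydroxymethyl)but-2-enoate | C/C=C(/CO)C(=O)[O-].[Cs+] | intermediate
13 | (2S,3S)-2-[(E)-3-(3,4-dimethoxyphenyl)prop-2-en-1-yl]-3-hydroxy-3-(4-methoxyphenyl)propyl (Z)-2-(hydroxymethyl)but-2-enoate | C/C=C(/CO)C(=O)OC[C@H](C/C=C/c1ccc(OC)c(OC)c1)[C@H](O)c1ccc(OC)cc1 | target

Total step count: 9. Longest linear sequence: 5 steps (steps 1, 3, 4, 5, 9, from compound 1).

Steps most likely to fail

Step 3. The electron-rich cinnamyl bromide may be lost by ionisation, oligomerisation or attack of the amide base. A slow C-alkylation would also let retro-aldol cleavage of the benzylic lithium aldolate and epimerisation at C2 compete. The fallback sets out from 2 and comes back at 6. The same dianion would be alkylated with allyl bromide, a stable and fast electrophile (LDA, THF, −78 → −30 °C), to give ethyl (2R,3S)-3-hydroxy-3-(4-methoxyphenyl)-2-(prop-2-en-1-yl)propanoate F1 with the same anti induction. Olefin cross-metathesis of F1 with commercial 3,4-dimethoxystyrene (Hoveyda–Grubbs II catalyst, CH2Cl2, 40 °C) should then attach the aryl group E-selectively and give 6.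

Step 9. Displacement at the β-branched primary carbon may be slow, so that intramolecular O-alkylation by the free benzylic hydroxyl (oxetane formation) or fragmentation of the hydroxy tosylate consumes 8. The fallback forms the ester by acyl transfer instead; it sets out from 7 (drawing on 11) and comes back at 13. Silylation of 11 (TBSCl, imidazole, DMF) should give methyl (Z)-2-{[(tert-butyldimethylsilyl)oxy]methyl}but-2-enoate F2, and saponification (LiOH, THF/H2O, then mild acid) the acid (Z)-2-{[(tert-butyldimethylsilyl)oxy]methyl}but-2-enoic acid F3. Activation with 2,4,6-trichlorobenzoyl chloride and Et3N in toluene gives the mixed anhydride (Z)-2-{[(tert-butyldimethylsilyl)oxy]methyl}but-2-enoic 2,4,6-trichlorobenzoic anhydride F4. Without a nucleophilic catalyst, to avoid Z/E isomerisation, F4 should acylate the primary hydroxyl of 7 selectively and give the silyl-protected ester (2S,3S)-2-[(E)-3-(3,4-dimethoxyphenyl)prop-2-en-1-yl]-3-hydroxy-3-(4-methoxyphenyl)propyl (Z)-2-{[(tert-butyldimethylsilyl)oxy]methyl}but-2-enoate F5. Desilylation with HF·pyridine in THF/pyridine at 0 °C, buffered to prevent acyl migration and ionisation of the benzylic alcohol, would give 13.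

Step 7. Protodestannylation or homocoupling of the alkenylstannane may outrun CO insertion under the oxidative conditions. The fallback sets out from 10 and comes back at 11. Iododestannylation (I2, CH2Cl2, 0 °C) should give (Z)-2-iodobut-2-en-1-ol F6 with retention of geometry. A Pd(0)-catalysed methoxycarbonylation of the C–I bond (PdCl2(PPh3)2, CO 1 atm, MeOH, Et3N, 50 °C) would then deliver 11, with methanol as solvent outcompeting intramolecular trapping by the hydroxyl.

Further compounds
F1 | step 3 | ethyl (2R,3S)-3-hydroxy-3-(4-methoxyphenyl)-2-(prop-2-en-1-yl)propanoate | CCOC(=O)[C@H](CC=C)[C@H](O)c1ccc(OC)cc1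
F2 | step 9 | methyl (Z)-2-{[(tert-butyldimethylsilyl)oxy]methyl}but-2-enoate | C/C=C(/CO[Si](C)(C)C(C)(C)C)C(=O)OC
F3 | step 9 | (Z)-2-{[(tert-butyldimethylsilyl)oxy]methyl}but-2-enoic acid | C/C=C(/CO[Si](C)(C)C(C)(C)C)C(=O)O
F4 | step 9 | (Z)-2-{[(tert-butyldimethylsilyl)oxy]methyl}but-2-enoic 2,4,6-trichlorobenzoic anhydride | C/C=C(/CO[Si](C)(C)C(C)(C)C)C(=O)OC(=O)c1c(Cl)cc(Cl)cc1Cl
F5 | step 9 | (2S,3S)-2-[(E)-3-(3,4-dimethoxyphenyl)prop-2-en-1-yl]-3-hydroxy-3-(4-methoxyphenyl)propyl (Z)-2-{[(tert-butyldimethylsilyl)oxy]methyl}but-2-enoate | C/C=C(/CO[Si](C)(C)C(C)(C)C)C(=O)OC[C@H](C/C=C/c1ccc(OC)c(OC)c1)[C@H](O)c1ccc(OC)cc1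
F6 | step 7 | (Z)-2-iodobut-2-en-1-ol | C/C=C(/CO)I
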